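## Structural features

The target consists of two 2,3-diaryl-2,3-dihydrobenzofurans joined by the single bond C7'–C2. Unit 1 sits on ring A (O1, C2, C3) and carries an (E)-4-hydroxystyryl group at C4, OH at C6 and a 3,5-dihydroxyphenyl ring at C3. Unit 2 sits on ring C (O1', C2', C3') and carries OH at C4', a 2,4-dihydroxyphenyl ring at C2' and a 3,5-dihydroxyphenyl ring at C3'. There are four stereocentres in two adjacent pairs, C2/C3 and C2'/C3', each pair trans and all four S; flat ring C separates the pairs, so neither can direct the other. The fragile groups are the nine phenols, the E stilbene and the two benzylic ether bonds O1–C2 and O1'–C2', which lie ortho or para to oxygen donors and ionise easily under acid. A cation at C2, the styryl alkene at C4 and the electron-rich aryl ring at C3 are within reach of one another, so acid can divert the skeleton into carbocyclic isomers. The real difficulty is to place two bulky aryl groups on the neighbouring carbons C2 and C3 beside the doubly ortho-substituted ring A, with C3 controlled against a remote unit 2, and then to unmask nine phenols. The key step uses the fact that C2 and C3 are adjacent carbons each bearing one aryl group, ring C on the oxygenated C2 and the 3,5-dioxygenated ring on C3: this is the pattern left when an aryl group shifts from boron to the α-carbon of a ring A alkenylboronate while an aryl–palladium adds to the β-carbon, the boron marking the later oxygen.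

## Logic of the disconnections

**32 from 31.** The nine O–CH3 bonds are cut last. Methyl ethers are the only phenol masks present on all commercial building blocks that also survive t-BuLi, hydrazine, the carbenoid, palladium and peroxide. There is no gain in skeleton, only in compatibility. The demand is heavy: nine ethers must be cleaved without long-lived ionisation of O1–C2 or O1'–C2' and without protonating the stilbene.

**31 from 30.** The bond O1–C2 is cut. C2 is benzylic to ring C and para to the C4' oxygen, so the ring can be closed by displacement with inversion or through the cation, and both paths lead to the trans ring. Opening the ring turns C2/C3 into an acyclic 1,2-diaryl pair. The forward step needs the ring A phenol free before C2 is activated, so that oxygen and not the styryl alkene captures C2.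

**30 from 28 (through 29).** The C2–O bond is traced back to a C2–B bond and the phenol to its methoxymethyl ether. The oxygen at C2 is the footprint of boron, and oxidation is stereoretentive. The acetal must be removed while C2 is still on boron and under non-protic conditions, so that no benzylic cation can form and unit 2 is not re-opened.

**28 from 25, 11 and 13.** The bonds C2–C7' and C3–aryl are cut together. This is the most convergent cut available: it splits the molecule into three pieces and sets both new stereocentres in one step, C3 by the catalyst and C2 by the anti course of the addition. The demands are the highest of the route: a hindered β-aryl alkene, 1,2-shift in preference to direct alkenyl transfer, face selection by the ligand, and a single site of oxidative addition.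

**11 from 7 and 9; 7 from 5 and 6; 5 from 3 and 4; 3 from 2; 2 from 1; 9 from 8.** The cuts are the B–O bonds of the boron ligand, the C2=C3 alkene, the C4–vinyl bond, the acetal O–CH2 bond and one O–CH3 bond. Each is a standard two-component step. The ether ortho to the aldehyde is cleaved first, so the Lewis acid never meets the stilbene. The olefination must give the E alkenyl boronate on a doubly ortho-substituted aldehyde.

**13 from 12.** The S–O bond is cut; the step is a simple sulfonylation.

**25 from 24; 24 from 22 (through 23); 22 from 21; 21 from 20; 20 from 17 and 18 (through 19); 17 from 15 and 16; 15 from 14.** The C2'–C3' bond is cut as a carbene C–H insertion, which sets C3' by catalyst control. C2' is then corrected by ionisation of O1'–C2'. Behind that lie the C3'–aryl bond (Grignard addition and oxidation), the O–CH2 ether bond and the formyl C–C bond. The bromine at C7' is in the starting phenol and is carried through unchanged. The insertion must occur on a doubly ortho-substituted diaryl carbene with high face selectivity.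

## Other disconnections considered

**Alternative 1:** The cut goes through ring C itself. C4'–C3a', C7a'–C7' and C4'–C5' are broken, so ring C would arise from 2-bromocyclobut-2-enone A2 and the siloxyalkyne A3, which already carries C3' and C2'. On heating, A2 would open to bromo(vinyl)ketene and add (2+2) to A3. The vinylcyclobutenone would then undergo four-electron opening and six-electron closure to the phenol A1.
- In its favour: the polarity of ketene and ynol ether fixes the place of every substituent on ring C, including bromine at C7' and two differentiated oxygens. The stereocentres would come from an auxiliary-controlled aldol reaction and are not touched by the annulation.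
- Against it: A2 is a sensitive, non-commercial enone. C3' in A3 is propargylic and doubly activated, and must survive ester-to-ynolate homologation and heating without epimerisation. The sequence (auxiliary, aldol, silylation, ester, ynolate, annulation, methylation, desilylation, closure) is longer than steps 8–14.
- Comparison: on structure it addresses only unit 2 and would still need step 15 for C2/C3, so it replaces steps 8–14 and not the key step. On mechanism it is thermal and pericyclic, without catalyst induction on a hindered carbene, and on this point of regiochemical and stereochemical certainty it is the better plan. On step economy the chosen route is shorter.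

**Alternative 2:** The cut is the bond C3–C3a, traced back to the flavanone A5. The trivalent iodine reagent PhI(OAc)2 with H2SO4 in trimethyl orthoformate would oxidise A5 at C3. The ring A carbon would then shift from the carbonyl carbon to C3, contracting the pyranone to the dihydrofuran and leaving the former carbonyl carbon as the methyl ester of A4.
- In its favour: every step is a two-component reaction of a known type. C2 of A5 would be carried through with its configuration, so the oxygen-bearing centre is set directly and not through a cation. No organolithium is needed.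
- Against it: A4 carries a carboxylate where the 3,5-dimethoxyphenyl ring must stand, so hydrolysis, activation and a decarboxylative arylation through a C3 radical have to follow, and then a Heck reaction on the C4 bromide. The oxidant and strong acid threaten the electron-rich rings and the labile O1'–C2' bond of unit 2. A flavanone with so electron-rich a 2-aryl group can racemise by ring opening to the chalcone.
- Comparison: on structure it sets C2 first and C3 by relay from C2, while the chosen plan sets C3 by catalyst and C2 by the mechanism. On mechanism it avoids an unprecedented step, and in that respect it is the better plan. On step economy it is clearly longer after the union, and it shares the final deprotection problem.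

**Alternative 3:** The cut removes C2–C3 and O1–C2 together. Base would release the ring A ortho-quinone methide from the sulfone A7 and the ylide from the chiral benzylsulfonium salt A8, with the enantiomer of its thiolane chosen for the (2S,3S) product. The ylide carbon would add to C3 and the phenoxide would then displace the sulfide, closing the dihydrofuran of unit 1 as the bromide A6.
- In its favour: it is the most convergent union, it closes the trans ring in the same step, it needs no transition metal, and only a Heck reaction and the demethylation follow.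
- Against it: C3 is a prochiral terminus of a planar quinone methide. Its configuration would have to be dictated by a sulfonium stereo-element three bonds away through a reversible betaine, which is not secured for a semi-stabilised ylide. A8 is a very electron-rich benzylic sulfonium salt and can lose the sulfide by ionisation. The Heck reaction then falls on a hindered, electron-rich bromide late in the route.
- Comparison: on structure both plans form the same two stereocentres. On mechanism the chosen plan separates the tasks (catalyst for C3, stereospecific anti addition for C2), whereas here one reagent must control both. On step economy after the union the alternative is the better by one step. Its non-enantioselective form is used below as the fallback for step 15.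

Key step: step 15

**Remarks on the chemistry (assumptions, one line each)**
- The sense of induction of Rh2(S-PTAD)4, dirhodium tetrakis[(S)-(1-adamantyl)(phthalimido)acetate], in step 13 and of the MandyPhos antipode (2,2'-bis[α-(dimethylamino)benzyl]-1,1'-bis(diphenylphosphino)ferrocene) in step 15 is assigned by analogy; the antipode meant is the one that gives S at the new diarylmethine carbon.
- The pinacol ester 7 is converted into the mac ester 11 before the key step, because β-substituted alkenyl pinacol boronate complexes tend to transfer the alkenyl group directly to palladium; the carbon skeleton of precursor and product is unchanged.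
- The boron-bearing carbon of 28 is R; closure with inversion (step 17) or through the C2 cation both lead to the (2S) trans ring, so the structures of the plan needed no correction.
- The diol 9 is treated as non-commercial and is made in one step.
- Abbreviations in names: RA = 4-methoxy-2-[(E)-2-(4-methoxyphenyl)ethenyl]-6-(methoxymethoxy)phenyl; U2 = (2S,3S)-2-(2,4-dimethoxyphenyl)-3-(3,5-dimethoxyphenyl)-4-methoxy-2,3-dihydro-1-benzofuran-7-yl.

## Steps

Step 1
Reactants: 1 2-bromo-4,6-dimethoxybenzaldehyde
Product: 2 2-bromo-6-hydroxy-4-methoxybenzaldehyde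
Conditions: BCl3 (1.2 equiv), CH2Cl2, −78 → 0 °C; H2O
Reagents that add atoms: none
Why: Chelation-directed demethylation: BCl3 binds the formyl oxygen and cleaves only the ortho methoxy group through a six-membered chelate; it is done before the styryl group is present, so no alkene meets the Lewis acid.

Step 2
Reactants: 2 2-bromo-6-hydroxy-4-methoxybenzaldehyde
Product: 3 2-bromo-4-methoxy-6-(methoxymethoxy)benzaldehyde
Conditions: MOMCl, i-Pr2NEt, CH2Cl2, 0 °C → rt
Reagents that add atoms: chloromethyl methyl ether, COCCl
Why: O-alkylation of the hydrogen-bonded phenol (Williamson-type); the small acetal survives LiTMP, aryllithium and palladium and can later be removed without protic acid.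

Step 3
Reactants: 3 2-bromo-4-methoxy-6-(methoxymethoxy)benzaldehyde; 4 4-methoxystyrene
Product: 5 4-methoxy-2-[(E)-2-(4-methoxyphenyl)ethenyl]-6-(methoxymethoxy)benzaldehyde
Conditions: Pd(OAc)2 (5 mol %), P(o-tol)3 (10 mol %), Et3N, DMF, 100 °C
Reagents that add atoms: none
Why: Mizoroki–Heck reaction of an aryl bromide activated by the ortho formyl group; syn insertion and syn β-hydride elimination should give the E stilbene.

Step 4
Reactants: 5 4-methoxy-2-[(E)-2-(4-methoxyphenyl)ethenyl]-6-(methoxymethoxy)benzaldehyde; 6 bis(pinacolatoboryl)methane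
Product: 7 2-[(E)-2-RA-ethenyl]-4,4,5,5-tetramethyl-1,3,2-dioxaborolane
Conditions: LiTMP (from n-BuLi and 2,2,6,6-tetramethylpiperidine), 6, THF, 0 °C; then 5, −78 °C → rt; H2O
Reagents that add atoms: none
Why: Boron-Wittig olefination: the α-boryl carbanion of 6 adds to the aldehyde and syn elimination of lithium borate should give the E alkenyl boronate, as is usual with aromatic aldehydes.

Step 5
Reactants: 8 acenaphthoquinone
Product: 9 cis-1,2-dimethyl-1,2-dihydroacenaphthylene-1,2-diol (mac diol)
Conditions: MeMgBr (2.5 equiv), THF, 0 °C → rt; H2O; crystallisation of the cis diol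
Reagents that add atoms: methylmagnesium bromide, C[Mg]Br
Why: Double Grignard addition to the 1,2-diketone; only the cis (meso) diol can bridge boron, and it is separated from any trans isomer by crystallisation.

Step 6
Reactants: 7 2-[(E)-2-RA-ethenyl]-4,4,5,5-tetramethyl-1,3,2-dioxaborolane; 9 cis-1,2-dimethyl-1,2-dihydroacenaphthylene-1,2-diol
Product: 11 ring A (E)-alkenyl B(mac) boronate (cyclic ester of 10 with 9), via alkenylboronic acid 10 (not isolated)
Conditions: NaIO4, NH4OAc, acetone/H2O, rt; then 9, MgSO4, CH2Cl2, rt
Reagents that add atoms: none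
Why: Periodate cleaves the pinacol set free by hydrolysis and so drives the ester to the boronic acid, which condenses with diol 9 (boronic ester exchange); the mac ligand is installed because it is the known remedy for direct alkenyl transfer with β-substituted alkenyl boronates.

Step 7
Reactants: 12 3,5-dimethoxyphenol
Product: 13 3,5-dimethoxyphenyl trifluoromethanesulfonate
Conditions: Tf2O, pyridine, CH2Cl2, 0 °C
Reagents that add atoms: trifluoromethanesulfonic anhydride, O=S(=O)(OS(=O)(=O)C(F)(F)F)C(F)(F)F
Why: O-sulfonylation of the phenol gives the electrophile for the key step.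

Step 8
Reactants: 14 2-bromo-5-methoxyphenol
Product: 15 3-bromo-2-hydroxy-6-methoxybenzaldehyde
Conditions: MgCl2, Et3N, (CH2O)n, MeCN, reflux; 1 M HCl
Reagents that add atoms: paraformaldehyde (as formaldehyde), C=O
Why: Magnesium-mediated ortho-formylation (Casnati–Skattebøl): the magnesium phenoxide delivers formaldehyde only ortho to oxygen, and the one free ortho position is the carbon between OH and OMe; a second formaldehyde accepts the hydride.

Step 9
Reactants: 15 3-bromo-2-hydroxy-6-methoxybenzaldehyde; 16 2,4-dimethoxybenzyl alcohol
Product: 17 3-bromo-2-[(2,4-dimethoxybenzyl)oxy]-6-methoxybenzaldehyde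
Conditions: PPh3, DIAD, THF, 0 °C → rt
Reagents that add atoms: none
Why: Mitsunobu etherification of an acidic salicylaldehyde phenol with a primary benzylic alcohol; it avoids the unstable 2,4-dimethoxybenzyl halide.

Step 10
Reactants: 18 1-bromo-3,5-dimethoxybenzene; 17 3-bromo-2-[(2,4-dimethoxybenzyl)oxy]-6-methoxybenzaldehyde
Product: 20 racemic {3-bromo-2-[(2,4-dimethoxybenzyl)oxy]-6-methoxyphenyl}(3,5-dimethoxyphenyl)methanol, via 3,5-dimethoxyphenylmagnesium bromide 19 (not isolated)
Conditions: Mg, I2 (cat.), THF, reflux; then 17, THF, 0 °C; H2O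
Reagents that add atoms: none
Why: Grignard formation and 1,2-addition to the aldehyde; the aryl bromide of 17 does not exchange with an arylmagnesium reagent at 0 °C, and the racemic carbinol centre is removed in the next step.

Step 11
Reactants: 20 racemic {3-bromo-2-[(2,4-dimethoxybenzyl)oxy]-6-methoxyphenyl}(3,5-dimethoxyphenyl)methanol
Product: 21 {3-bromo-2-[(2,4-dimethoxybenzyl)oxy]-6-methoxyphenyl}(3,5-dimethoxyphenyl)methanone
Conditions: Dess–Martin periodinane, NaHCO3, CH2Cl2, rt
Reagents that add atoms: none
Why: Buffered periodinane oxidation of a hindered benzhydrol to the ketone, without acid that would cleave the electron-rich benzyl ether.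

Step 12
Reactants: 21 {3-bromo-2-[(2,4-dimethoxybenzyl)oxy]-6-methoxyphenyl}(3,5-dimethoxyphenyl)methanone
Product: 22 hydrazone of 21
Conditions: N2H4·H2O (excess), AcOH (cat.), EtOH, 80 °C, sealed tube
Reagents that add atoms: hydrazine (as hydrate), NN
Why: Condensation to the free hydrazone, under forcing conditions because the ketone is doubly ortho-substituted; both C=N isomers lead to the same diazo compound.

Step 13
Reactants: 22 hydrazone of 21
Product: 24 (2R,3S)-7-bromo-2-(2,4-dimethoxyphenyl)-3-(3,5-dimethoxyphenyl)-4-methoxy-2,3-dihydro-1-benzofuran (cis), via diaryldiazomethane 23 (not isolated)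
Conditions: MnO2, MeCN, 0 °C; then Rh2(S-PTAD)4 (1 mol %), 0 °C → rt
Reagents that add atoms: none
Why: Oxidation to the donor/donor diazo compound and dirhodium-catalysed intramolecular carbene insertion into the benzylic ether C–H bond (1,5-insertion, five-membered ring); the chiral carboxylate ligands select the carbene face and so set C3' as S, the concerted insertion should give the cis ring, and the benzylic C–H bond is far more hydridic than the competing methoxy C–H bond.

Step 14
Reactants: 24 (2R,3S)-7-bromo-2-(2,4-dimethoxyphenyl)-3-(3,5-dimethoxyphenyl)-4-methoxy-2,3-dihydro-1-benzofuran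
Product: 25 (2S,3S)-7-bromo-2-(2,4-dimethoxyphenyl)-3-(3,5-dimethoxyphenyl)-4-methoxy-2,3-dihydro-1-benzofuran (trans; U2–Br)
Conditions: TFA (2 equiv), CH2Cl2, 0 °C
Reagents that add atoms: none
Why: Acid-mediated epimerisation: reversible ionisation of O1'–C2' (cation stabilised by the 2,4-dimethoxyphenyl group) and re-closure should give the more stable trans ring, while C3' is not involved.

Step 15
Reactants: 25 U2–Br; 11 ring A (E)-alkenyl B(mac) boronate; 13 3,5-dimethoxyphenyl trifluoromethanesulfonate
Product: 28 B(mac) ester of (1R,2S)-1-U2-2-(3,5-dimethoxyphenyl)-2-RA-ethylboronic acid (boron on C2 and the two aryl groups on C3 in benzofuran numbering), via unit 2 aryllithium 26 (not isolated), via lithium borate complex 27 (not isolated)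
Conditions: t-BuLi (2.0 equiv), THF, −78 °C; 11, −78 °C → rt; then 13, KOTf, Pd(OAc)2 (5 mol %), (Sp,Sp)-MandyPhos (6 mol %), THF, 60 °C
Reagents that add atoms: none
Why: Proposed new method: aryllithium 26 adds to boron of 11 to give borate 27 with an electron-rich alkene, oxidative addition of 13 to zerovalent palladium (from Pd(OAc)2 and MandyPhos) gives a cationic aryl–palladium species that binds this alkene and induces 1,2-shift of ring C from boron to C2 anti to palladium, which bonds to C3, and reductive elimination then forms the C3–aryl bond with retention; the closest known reaction type is the enantioselective conjunctive cross-coupling of alkenylboron ate complexes with aryl triflates under Pd(OAc)2 and a chiral diphosphine, established for vinyl and β-alkyl alkenyl boronates (the latter with the mac ligand) but not for a β-aryl alkene flanked by two ortho substituents. No ring is closed in this step. C3 is set by the catalyst, because the ligand selects the alkene face to which palladium binds, and C2 follows from anti addition across the E alkene, which gives the (1R,2S) erythro pair. The step needs 1,2-shift in preference to direct transfer of the alkenyl group to palladium, and the mac ligand on boron is there to secure this. It needs the triflate as the only site of oxidative addition, which holds because the bromide of 25 is consumed by exchange beforehand and KOTf precipitates the bromide ion that would block the cationic palladium. It needs reaction at the borate alkene and not at the stilbene, which the much higher nucleophilicity of an alkene on tetracoordinate boron should secure. Face selection must come from the ligand, since the stereocentres of unit 2 lie five or more bonds from C3.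

Step 16
Reactants: 28 B(mac) ester of (1R,2S)-1-U2-2-(3,5-dimethoxyphenyl)-2-RA-ethylboronic acid
Product: 30 (1R,2S)-1-U2-2-(3,5-dimethoxyphenyl)-2-{2-hydroxy-4-methoxy-6-[(E)-2-(4-methoxyphenyl)ethenyl]phenyl}ethanol, via phenol boronate 29 (not isolated)
Conditions: TMSOTf, 2,2'-bipyridyl, CH2Cl2, 0 °C → rt; H2O; then NaOH (3 M), H2O2 (30 %), THF, 0 °C → rt
Reagents that add atoms: hydrogen peroxide, OO
Why: The acetal is cleaved under buffered, non-protic conditions while C2 still carries boron, so no ionisable benzylic C–O bond is present and unit 2 is not re-opened; alkaline peroxide then oxidises the C–B bond with retention (1,2-shift of carbon from boron to oxygen) to the (R) carbinol.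

Step 17
Reactants: 30 (1R,2S)-1-U2-2-(3,5-dimethoxyphenyl)-2-{2-hydroxy-4-methoxy-6-[(E)-2-(4-methoxyphenyl)ethenyl]phenyl}ethanol
Product: 31 (2S,3S)-3-(3,5-dimethoxyphenyl)-6-methoxy-4-[(E)-2-(4-methoxyphenyl)ethenyl]-2-U2-2,3-dihydro-1-benzofuran (nonamethyl ether of the target)
Conditions: PPh3, DIAD, THF, 0 °C → rt
Reagents that add atoms: none
Why: Intramolecular Mitsunobu etherification (5-exo-tet): the ring A phenoxide displaces the activated benzylic oxygen with inversion, which turns the erythro pair into the (2S,3S) trans ring; any ionisation of this electron-rich centre should lead to the same, more stable trans ether.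

Step 18
Reactants: 31 nonamethyl ether of the target
Product: 32 (2S,3S)-3-(3,5-dihydroxyphenyl)-2-[(2S,3S)-2-(2,4-dihydroxyphenyl)-3-(3,5-dihydroxyphenyl)-4-hydroxy-2,3-dihydro-1-benzofuran-7-yl]-4-[(E)-2-(4-hydroxyphenyl)ethenyl]-2,3-dihydro-1-benzofuran-6-ol (CNP0397447.1)
Conditions: BBr3 (excess), CH2Cl2, −78 → 0 °C; inverse quench into cold aq. NaHCO3/MeOH
Reagents that add atoms: none
Why: Lewis-acid cleavage of the nine aryl methyl ethers (bromide attacks the methyl group of each boron-bound ether); both rings are already the more stable trans isomers, so reversible ionisation at C2 or C2' should not change configuration, and the cold buffered quench keeps HBr from the stilbene.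

## Compound list

1 | 2-bromo-4,6-dimethoxybenzaldehyde | O=Cc1c(Br)cc(OC)cc1OC | starting material
2 | 2-bromo-6-hydroxy-4-methoxybenzaldehyde | O=Cc1c(Br)cc(OC)cc1O | intermediate
3 | 2-bromo-4-methoxy-6-(methoxymethoxy)benzaldehyde | O=Cc1c(Br)cc(OC)cc1OCOC | intermediate
4 | 4-methoxystyrene | C=Cc1ccc(OC)cc1 | starting material
5 | 4-methoxy-2-[(E)-2-(4-methoxyphenyl)ethenyl]-6-(methoxymethoxy)benzaldehyde | O=Cc1c(/C=C/c2ccc(OC)cc2)cc(OC)cc1OCOC | intermediate
6 | bis(pinacolatoboryl)methane | CC1(C)OB(CB2OC(C)(C)C(C)(C)O2)OC1(C)C | starting material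
7 | 2-[(E)-2-RA-ethenyl]-4,4,5,5-tetramethyl-1,3,2-dioxaborolane (ring A alkenyl pinacol boronate) | COCOc1cc(OC)cc(/C=C/c2ccc(OC)cc2)c1/C=C/B1OC(C)(C)C(C)(C)O1 | intermediate
8 | acenaphthoquinone (acenaphthylene-1,2-dione) | O=C1C(=O)c2cccc3cccc1c23 | starting material
9 | cis-1,2-dimethyl-1,2-dihydroacenaphthylene-1,2-diol (meso, mac diol) | C[C@]1(O)[C@@](C)(O)c2cccc3cccc1c23 | intermediate
10 | [(E)-2-RA-ethenyl]boronic acid | COCOc1cc(OC)cc(/C=C/c2ccc(OC)cc2)c1/C=C/B(O)O | intermediate (not isolated)
11 | cyclic ester of 10 with cis-diol 9 (ring A (E)-alkenyl B(mac) boronate) | COCOc1cc(OC)cc(/C=C/c2ccc(OC)cc2)c1/C=C/B1O[C@]2(C)c3cccc4cccc(c34)[C@]2(C)O1 | intermediate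
12 | 3,5-dimethoxyphenol | COc1cc(O)cc(OC)c1 | starting material
13 | 3,5-dimethoxyphenyl trifluoromethanesulfonate | COc1cc(OC)cc(OS(=O)(=O)C(F)(F)F)c1 | intermediate
14 | 2-bromo-5-methoxyphenol | COc1ccc(Br)c(O)c1 | starting material
15 | 3-bromo-2-hydroxy-6-methoxybenzaldehyde | O=Cc1c(O)c(Br)ccc1OC | intermediate
16 | 2,4-dimethoxybenzyl alcohol | COc1ccc(CO)c(OC)c1 | starting material
17 | 3-bromo-2-[(2,4-dimethoxybenzyl)oxy]-6-methoxybenzaldehyde | O=Cc1c(OCc2ccc(OC)cc2OC)c(Br)ccc1OC | intermediate
18 | 1-bromo-3,5-dimethoxybenzene | COc1cc(Br)cc(OC)c1 | starting material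
19 | 3,5-dimethoxyphenylmagnesium bromide | COc1cc(OC)cc([Mg]Br)c1 | intermediate (not isolated)
20 | {3-bromo-2-[(2,4-dimethoxybenzyl)oxy]-6-methoxyphenyl}(3,5-dimethoxyphenyl)methanol (racemic) | OC(c1cc(OC)cc(OC)c1)c1c(OCc2ccc(OC)cc2OC)c(Br)ccc1OC | intermediate
21 | {3-bromo-2-[(2,4-dimethoxybenzyl)oxy]-6-methoxyphenyl}(3,5-dimethoxyphenyl)methanone | O=C(c1cc(OC)cc(OC)c1)c1c(OCc2ccc(OC)cc2OC)c(Br)ccc1OC | intermediate
22 | hydrazone of 21 (C=N isomers) | NN=C(c1cc(OC)cc(OC)c1)c1c(OCc2ccc(OC)cc2OC)c(Br)ccc1OC | intermediate
23 | {3-bromo-2-[(2,4-dimethoxybenzyl)oxy]-6-methoxyphenyl}(3,5-dimethoxyphenyl)diazomethane | [N-]=[N+]=C(c1cc(OC)cc(OC)c1)c1c(OCc2ccc(OC)cc2OC)c(Br)ccc1OC | intermediate (not isolated)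
24 | (2R,3S)-7-bromo-2-(2,4-dimethoxyphenyl)-3-(3,5-dimethoxyphenyl)-4-methoxy-2,3-dihydro-1-benzofuran (cis) | Brc1ccc(OC)c2c1O[C@@H](c1ccc(OC)cc1OC)[C@H]2c1cc(OC)cc(OC)c1 | intermediate
25 | (2S,3S)-7-bromo-2-(2,4-dimethoxyphenyl)-3-(3,5-dimethoxyphenyl)-4-methoxy-2,3-dihydro-1-benzofuran (trans, U2–Br) | Brc1ccc(OC)c2c1O[C@H](c1ccc(OC)cc1OC)[C@H]2c1cc(OC)cc(OC)c1 | intermediate
26 | U2–Li (unit 2 aryllithium, lithiated at C7') | [Li]c1ccc(OC)c2c1O[C@H](c1ccc(OC)cc1OC)[C@H]2c1cc(OC)cc(OC)c1 | intermediate (not isolated)
27 | lithium borate from 26 and 11 (tetracoordinate ate complex) | [Li+].COCOc1cc(OC)cc(/C=C/c2ccc(OC)cc2)c1/C=C/[B-]1(O[C@]2(C)c3cccc4cccc(c34)[C@]2(C)O1)c1ccc(OC)c2c1O[C@H](c1ccc(OC)cc1OC)[C@H]2c1cc(OC)cc(OC)c1 | intermediate (not isolated)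
28 | B(mac) ester of (1R,2S)-1-U2-2-(3,5-dimethoxyphenyl)-2-RA-ethylboronic acid | COCOc1cc(OC)cc(/C=C/c2ccc(OC)cc2)c1[C@H](c1cc(OC)cc(OC)c1)[C@@H](B1O[C@]2(C)c3cccc4cccc(c34)[C@]2(C)O1)c1ccc(OC)c2c1O[C@H](c1ccc(OC)cc1OC)[C@H]2c1cc(OC)cc(OC)c1 | intermediate
29 | phenol corresponding to 28 (methoxymethyl group removed) | Oc1cc(OC)cc(/C=C/c2ccc(OC)cc2)c1[C@H](c1cc(OC)cc(OC)c1)[C@@H](B1O[C@]2(C)c3cccc4cccc(c34)[C@]2(C)O1)c1ccc(OC)c2c1O[C@H](c1ccc(OC)cc1OC)[C@H]2c1cc(OC)cc(OC)c1 | intermediate (not isolated)
30 | (1R,2S)-1-U2-2-(3,5-dimethoxyphenyl)-2-{2-hydroxy-4-methoxy-6-[(E)-2-(4-methoxyphenyl)ethenyl]phenyl}ethanol | Oc1cc(OC)cc(/C=C/c2ccc(OC)cc2)c1[C@H](c1cc(OC)cc(OC)c1)[C@@H](O)c1ccc(OC)c2c1O[C@H](c1ccc(OC)cc1OC)[C@H]2c1cc(OC)cc(OC)c1 | intermediate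
31 | (2S,3S)-3-(3,5-dimethoxyphenyl)-6-methoxy-4-[(E)-2-(4-methoxyphenyl)ethenyl]-2-U2-2,3-dihydro-1-benzofuran | COc1ccc(/C=C/c2cc(OC)cc3c2[C@H](c2cc(OC)cc(OC)c2)[C@@H](c2ccc(OC)c4c2O[C@H](c2ccc(OC)cc2OC)[C@H]4c2cc(OC)cc(OC)c2)O3)cc1 | intermediate
32 | (2S,3S)-3-(3,5-dihydroxyphenyl)-2-[(2S,3S)-2-(2,4-dihydroxyphenyl)-3-(3,5-dihydroxyphenyl)-4-hydroxy-2,3-dihydro-1-benzofuran-7-yl]-4-[(E)-2-(4-hydroxyphenyl)ethenyl]-2,3-dihydro-1-benzofuran-6-ol | Oc1ccc(/C=C/c2cc(O)cc3c2[C@H](c2cc(O)cc(O)c2)[C@@H](c2ccc(O)c4c2O[C@H](c2ccc(O)cc2O)[C@H]4c2cc(O)cc(O)c2)O3)cc1 | target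

## Step count and least certain steps

Total: 18 steps. Longest linear sequence: 11 steps (steps 8–14, then 15–18).

**Step 15 (key step).** What may go wrong: the alkenyl group may pass directly from the borate to aryl–palladium without 1,2-shift, because the β-aryl alkene is flanked by two ortho substituents and binds palladium poorly. Face selection may be weak if the ligand is mismatched with unit 2. Residual bromide may inhibit the cationic palladium, and the aryllithium may deprotonate C3' and open unit 2 before it reaches boron.
Fallback (known chemistry), setting out from 25 and 2 and returning at 31: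
- 25 is lithiated with t-BuLi and formylated with DMF to the aldehyde U2–CHO F1, reduced with NaBH4 to the benzylic alcohol U2–CH2OH F2, and converted with tetrahydrothiophene and HBF4·OEt2 into the sulfonium tetrafluoroborate F3.
- In parallel, 2 is treated with two equivalents of 19 to give the racemic diol 3-bromo-2-[(3,5-dimethoxyphenyl)(hydroxy)methyl]-5-methoxyphenol F4, which with sodium p-toluenesulfinate and acid gives the sulfone F5.
- Cs2CO3 releases the ortho-quinone methide from F5 and the ylide from F3. Conjugate addition and displacement of the sulfide should give the trans ring without control of its absolute sense, that is the wanted bromide F6 together with its (2R,3R) unit 1 diastereomer F7. The two are separable by chromatography because unit 2 is a single enantiomer.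
- Heck reaction of F6 with 4 (Pd(OAc)2, P(o-tol)3, Et3N, DMF) gives 31.

**Step 13 (with step 12).** What may go wrong: condensation of hydrazine with the doubly ortho-substituted ketone may be sluggish, the diazo compound may dimerise to the azine, or the ortho methoxy group may weaken the enantioface selection of the carbene.
Fallback, setting out from 21 and returning at 25:
- LiTMP deprotonates the benzylic ether carbon of 21, and the carbanion adds to the ketone to give the 3-hydroxy-2,3-dihydrobenzofuran F8.
- TsOH dehydrates F8 to 7-bromo-2-(2,4-dimethoxyphenyl)-3-(3,5-dimethoxyphenyl)-4-methoxybenzofuran F9.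
- Ionic hydrogenation (Et3SiH, TFA) should give the racemic trans ring, that is 25 together with its enantiomer F10; the two are separated by preparative chromatography on a chiral stationary phase.

**Step 18.** What may go wrong: the Lewis acid may re-open the O1–C2 bond and the C2 cation may be trapped by the C4 styryl alkene (five-membered carbocycle), or acid set free at the quench may protonate the stilbene and the C3 aryl ring may close onto it. Both are known weaknesses of a 4-styryl-3-aryl-dihydrobenzofuran.
Fallback, setting out from 28 and returning at 32 (demethylation while C2 is still on boron, so that no ionisable C2–O bond exists):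
- BBr3 on 28 cleaves the nine methyl ethers and the acetal, and hydrolytic work-up should give the decahydroxy boronic acid F11.
- NaBO3·4H2O in THF/H2O oxidises the C–B bond to the benzylic alcohol F12.
- Brief exposure to dilute AcOH forms the para-quinone methide at C2 (para to the C4' phenol), which the free ring A phenol should capture to give the trans ring of 32.

**Step 17.** What may go wrong: the activated, electron-rich benzylic alcohol may eliminate to the triarylethylene or alkylate the hydrazide, or activation of the hindered carbinol may be slow.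
Fallback, setting out from 30 and returning at 31: closure through the C2 cation with catalytic camphorsulfonic acid in CH2Cl2 at 0 °C, under thermodynamic control and stopped as soon as 30 is consumed. The free phenol is already in place to outrun the alkene. No new compound is involved.

## Further compounds

F1 | step 15 | (2S,3S)-2-(2,4-dimethoxyphenyl)-3-(3,5-dimethoxyphenyl)-4-methoxy-2,3-dihydro-1-benzofuran-7-carbaldehyde (U2–CHO) | O=Cc1ccc(OC)c2c1O[C@H](c1ccc(OC)cc1OC)[C@H]2c1cc(OC)cc(OC)c1
F2 | step 15 | U2–CH2OH | OCc1ccc(OC)c2c1O[C@H](c1ccc(OC)cc1OC)[C@H]2c1cc(OC)cc(OC)c1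
F3 | step 15 | 1-(U2-methyl)thiolan-1-ium tetrafluoroborate | C1CC[S+](C1)Cc1ccc(OC)c2c1O[C@H](c1ccc(OC)cc1OC)[C@H]2c1cc(OC)cc(OC)c1.F[B-](F)(F)F
F4 | step 15 | 3-bromo-2-[(3,5-dimethoxyphenyl)(hydroxy)methyl]-5-methoxyphenol (racemic) | OC(c1cc(OC)cc(OC)c1)c1c(Br)cc(OC)cc1O
F5 | step 15 | 3-bromo-2-[(3,5-dimethoxyphenyl)(4-methylphenylsulfonyl)methyl]-5-methoxyphenol (racemic) | Cc1ccc(cc1)S(=O)(=O)C(c1cc(OC)cc(OC)c1)c1c(Br)cc(OC)cc1O
F6 | step 15 | (2S,3S)-4-bromo-3-(3,5-dimethoxyphenyl)-6-methoxy-2-U2-2,3-dihydro-1-benzofuran | Brc1cc(OC)cc2c1[C@H](c1cc(OC)cc(OC)c1)[C@@H](c1ccc(OC)c3c1O[C@H](c1ccc(OC)cc1OC)[C@H]3c1cc(OC)cc(OC)c1)O2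
F7 | step 15 | (2R,3R)-4-bromo-3-(3,5-dimethoxyphenyl)-6-methoxy-2-U2-2,3-dihydro-1-benzofuran (unwanted diastereomer) | Brc1cc(OC)cc2c1[C@@H](c1cc(OC)cc(OC)c1)[C@H](c1ccc(OC)c3c1O[C@H](c1ccc(OC)cc1OC)[C@H]3c1cc(OC)cc(OC)c1)O2
F8 | step 13 | 7-bromo-2-(2,4-dimethoxyphenyl)-3-(3,5-dimethoxyphenyl)-4-methoxy-2,3-dihydro-1-benzofuran-3-ol (mixture of stereoisomers) | OC1(c2cc(OC)cc(OC)c2)C(c2ccc(OC)cc2OC)Oc2c(Br)ccc(OC)c21
F9 | step 13 | 7-bromo-2-(2,4-dimethoxyphenyl)-3-(3,5-dimethoxyphenyl)-4-methoxy-1-benzofuran | Brc1ccc(OC)c2c(-c3cc(OC)cc(OC)c3)c(-c3ccc(OC)cc3OC)oc12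
F10 | step 13 | (2R,3R)-7-bromo-2-(2,4-dimethoxyphenyl)-3-(3,5-dimethoxyphenyl)-4-methoxy-2,3-dihydro-1-benzofuran (enantiomer of 25) | Brc1ccc(OC)c2c1O[C@@H](c1ccc(OC)cc1OC)[C@@H]2c1cc(OC)cc(OC)c1
F11 | step 18 | (1R,2S)-2-(3,5-dihydroxyphenyl)-2-{2,4-dihydroxy-6-[(E)-2-(4-hydroxyphenyl)ethenyl]phenyl}-1-[(2S,3S)-2-(2,4-dihydroxyphenyl)-3-(3,5-dihydroxyphenyl)-4-hydroxy-2,3-dihydro-1-benzofuran-7-yl]ethylboronic acid | Oc1ccc(/C=C/c2cc(O)cc(O)c2[C@H](c2cc(O)cc(O)c2)[C@@H](B(O)O)c2ccc(O)c3c2O[C@H](c2ccc(O)cc2O)[C@H]3c2cc(O)cc(O)c2)cc1
F12 | step 18 | (1R,2S)-2-(3,5-dihydroxyphenyl)-2-{2,4-dihydroxy-6-[(E)-2-(4-hydroxyphenyl)ethenyl]phenyl}-1-[(2S,3S)-2-(2,4-dihydroxyphenyl)-3-(3,5-dihydroxyphenyl)-4-hydroxy-2,3-dihydro-1-benzofuran-7-yl]ethanol | Oc1ccc(/C=C/c2cc(O)cc(O)c2[C@H](c2cc(O)cc(O)c2)[C@@H](O)c2ccc(O)c3c2O[C@H](c2ccc(O)cc2O)[C@H]3c2cc(O)cc(O)c2)cc1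
F0 | step 17 | none | none
A1 | alternative 1 | 4-bromo-2-[2-(tert-butyldimethylsilyloxy)-2-(2,4-dimethoxyphenyl)-1-(3,5-dimethoxyphenyl)ethyl]-3-(triisopropylsilyloxy)phenol, configured as in the SMILES | Brc1ccc(O)c([C@H](c2cc(OC)cc(OC)c2)[C@H](O[Si](C)(C)C(C)(C)C)c2ccc(OC)cc2OC)c1O[Si](C(C)C)(C(C)C)C(C)C
A2 | alternative 1 | 2-bromocyclobut-2-en-1-one | O=C1CC=C1Br
A3 | alternative 1 | triisopropylsilyl ynol ether of the C3'/C2' side chain, [4-(tert-butyldimethylsilyloxy)-4-(2,4-dimethoxyphenyl)-3-(3,5-dimethoxyphenyl)but-1-ynyloxy]triisopropylsilane | CC(C)[Si](OC#C[C@H](c1cc(OC)cc(OC)c1)[C@H](O[Si](C)(C)C(C)(C)C)c1ccc(OC)cc1OC)(C(C)C)C(C)C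
A4 | alternative 2 | methyl (2S,3S)-4-bromo-6-methoxy-2-U2-2,3-dihydro-1-benzofuran-3-carboxylate | Brc1cc(OC)cc2c1[C@H](C(=O)OC)[C@@H](c1ccc(OC)c3c1O[C@H](c1ccc(OC)cc1OC)[C@H]3c1cc(OC)cc(OC)c1)O2
A5 | alternative 2 | (2S)-5-bromo-7-methoxy-2-U2-chroman-4-one | O=C1C[C@@H](c3ccc(OC)c4c3O[C@H](c3ccc(OC)cc3OC)[C@H]4c3cc(OC)cc(OC)c3)Oc2cc(OC)cc(Br)c12
A6 | alternative 3 | (2S,3S)-4-bromo-3-(3,5-dimethoxyphenyl)-6-methoxy-2-U2-2,3-dihydro-1-benzofuran | Brc1cc(OC)cc2c1[C@H](c1cc(OC)cc(OC)c1)[C@@H](c1ccc(OC)c3c1O[C@H](c1ccc(OC)cc1OC)[C@H]3c1cc(OC)cc(OC)c1)O2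
A7 | alternative 3 | 3-bromo-2-[(3,5-dimethoxyphenyl)(4-methylphenylsulfonyl)methyl]-5-methoxyphenol | Cc1ccc(cc1)S(=O)(=O)C(c1cc(OC)cc(OC)c1)c1c(Br)cc(OC)cc1O
A8 | alternative 3 | trans-2,5-dimethyl-1-(U2-methyl)thiolan-1-ium tetrafluoroborate (one enantiomer of the thiolane, drawn without its configuration) | CC1CCC(C)[S+]1Cc1ccc(OC)c2c1O[C@H](c1ccc(OC)cc1OC)[C@H]2c1cc(OC)cc(OC)c1.F[B-](F)(F)F
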